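**Plan**

1. Retrosynthesis: the side-chain ester C–O bond is cut first (to (R)-shikonin and 3-acetoxy-3-methylbutanoic acid), then the C1 quinone oxygen is taken off (1-naphthol level), then the quinone ring is opened at C2–C3 and at C4–C4a (naphthoquinone numbering).
2. Enabling feature: C3(H)–C4(=O) is a ketene in disguise, and C1=C2 together with the C4a=C8a bond of the benzenoid ring completes a hexatriene. A cis-aryl vinyl diazomethyl ketone therefore gives both bonds in one operation: Wolff shift of C2 from the carbonyl carbon to the diazo carbon (C2–C3), then 6π closure of the ketene carbon onto C4a (C4–C4a).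
3. Forward: the benzenoid ring is bought (2,5-dihydroxybenzaldehyde) and its aldehyde becomes C1≡C2 of an aryl alkyne. The side chain is joined by acetylide acylation, the alkyne is turned into the cis-aryl enone and diazoketone, the second ring is closed in the key step and then oxidized to the quinone.
4. Stereochemistry: the only stereocentre (R, carbinol carbon) comes from Noyori transfer hydrogenation of the ynone. The alkene geometry needed for ring closure comes from hydroxyl-directed trans-hydrostannation, and the ester is made last without breaking the C–O bond at the stereocentre.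

Key step: step 10

Assumption: the target is drawn as one tautomer of a naphthazarin; the tautomers interconvert fast, so the route aims at the carbon skeleton and the (R) carbinol centre, and compounds 1, 4, 10 and 19 are taken as purchasable.

**Route**

Step 1
Reactants: 1 2,5-dihydroxybenzaldehyde
Product: 2 2,5-bis(methoxymethoxy)benzaldehyde
Conditions: MOMCl, i-Pr2NEt, CH2Cl2, 0 °C to rt
Reagents that add atoms: chloromethyl methyl ether, COCCl
Why: O-alkylation of both phenols (MOM ether formation) gives acetal ethers that should withstand the organolithium, tin, diazo and photochemical steps and come off at the end under mild acid.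

Step 2
Reactants: 2 2,5-bis(methoxymethoxy)benzaldehyde
Product: 3 2-ethynyl-1,4-bis(methoxymethoxy)benzene
Conditions: dimethyl (1-diazo-2-oxopropyl)phosphonate, K2CO3, MeOH, rt
Reagents that add atoms: dimethyl (1-diazo-2-oxopropyl)phosphonate, CC(=O)C(=[N+]=[N-])P(=O)(OC)OC
Why: Seyferth–Gilbert homologation in the Ohira–Bestmann variant should turn the non-enolizable aryl aldehyde into the terminal alkyne under mild carbonate conditions.

Step 3
Reactants: 4 4-methylpent-3-enoic acid
Product: 5 N-methoxy-N,4-dimethylpent-3-enamide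
Conditions: CDI, CH2Cl2, 0 °C to rt; then MeNHOMe·HCl, rt
Reagents that add atoms: N,O-dimethylhydroxylamine hydrochloride, CNOC.Cl
Why: Weinreb amide formation through the acyl imidazolide needs no strong base, so the β,γ-double bond should not move into conjugation.

Step 4
Reactants: 3 2-ethynyl-1,4-bis(methoxymethoxy)benzene; 5 N-methoxy-N,4-dimethylpent-3-enamide
Product: 6 1-[2,5-bis(methoxymethoxy)phenyl]-6-methylhept-5-en-1-yn-3-one
Conditions: n-BuLi, THF, −78 °C; then 5, −78 to −20 °C; NH4Cl (aq)
Reagents that add atoms: none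
Why: Acylation of the lithium acetylide by the Weinreb amide stops at the chelated tetrahedral intermediate and should release the ynone only on the mildly acidic quench.

Step 5
Reactants: 6 1-[2,5-bis(methoxymethoxy)phenyl]-6-methylhept-5-en-1-yn-3-one
Product: 7 (3R)-1-[2,5-bis(methoxymethoxy)phenyl]-6-methylhept-5-en-1-yn-3-ol
Conditions: Ru[(R,R)-TsNCH(Ph)CH(Ph)NH](p-cymene) (1 mol %), i-PrOH, rt
Reagents that add atoms: none
Why: Noyori asymmetric transfer hydrogenation of an alkynyl ketone, in which the alkynyl group takes the place of the aryl group of aryl ketones in the six-membered transition state, so the (R,R) catalyst should give the (R) alcohol under base-free conditions that leave the skipped enone unconjugated.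

Step 6
Reactants: 7 (3R)-1-[2,5-bis(methoxymethoxy)phenyl]-6-methylhept-5-en-1-yn-3-ol
Product: 8 (1Z,3R)-1-[2,5-bis(methoxymethoxy)phenyl]-6-methyl-2-(tributylstannyl)hepta-1,5-dien-3-ol (aryl and tin cis)
Conditions: Bu3SnH (slow addition), [(C5Me5)RuCl]4 (2 mol %), CH2Cl2, rt
Reagents that add atoms: tributyltin hydride, CCCC[SnH](CCCC)CCCC
Why: Ruthenium-catalysed trans-hydrostannation, in which hydrogen bonding of the propargylic OH to the Ru–Cl unit should steer tin to the proximal alkyne carbon and trans addition places aryl and tin cis, the geometry the later ring closure needs.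

Step 7
Reactants: 8 (1Z,3R)-1-[2,5-bis(methoxymethoxy)phenyl]-6-methyl-2-(tributylstannyl)hepta-1,5-dien-3-ol
Product: 9 tert-butyldimethylsilyl ether of 8, (1Z,3R)
Conditions: TBSCl, imidazole, DMAP (cat.), DMF, rt to 40 °C
Reagents that add atoms: tert-butyldimethylsilyl chloride, CC(C)(C)[Si](C)(C)Cl
Why: Silylation of the secondary alcohol masks it against the acid chloride of step 8 and the amide base of step 9.

Step 8
Reactants: 9 silyl ether stannane; 10 acetyl chloride
Product: 11 (3Z)-4-[2,5-bis(methoxymethoxy)phenyl]-3-[(1R)-1-(tert-butyldimethylsilyloxy)-4-methylpent-3-enyl]but-3-en-2-one (aryl and acetyl cis)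
Conditions: Pd2(dba)3 (2.5 mol %), P(2-furyl)3, CuI (10 mol %), THF, 50 °C
Reagents that add atoms: none
Why: Stille acylation of an alkenylstannane by an acid chloride proceeds with retention of alkene geometry, and CuI with a weakly donating phosphine should speed tin-to-palladium transfer from the hindered stannane.

Step 9
Reactants: 11 cis-aryl methyl enone
Product: 13 (3Z)-4-[2,5-bis(methoxymethoxy)phenyl]-3-[(1R)-1-(tert-butyldimethylsilyloxy)-4-methylpent-3-enyl]-1-diazobut-3-en-2-one, via trifluoroacetyl diketone 12 (not isolated)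
Conditions: LiN(SiMe3)2, THF, −78 °C; CF3CO2CH2CF3; NH4Cl (aq); then MsN3, Et3N, H2O, MeCN, rt
Reagents that add atoms: methanesulfonyl azide, CS(=O)(=O)N=[N+]=[N-]; 2,2,2-trifluoroethyl trifluoroacetate, O=C(OCC(F)(F)F)C(F)(F)F (its acyl group stays only in 12)
Why: Detrifluoroacetylative diazo transfer (kinetic enolization of the methyl ketone, Claisen trifluoroacetylation, Regitz-type diazo transfer with loss of the trifluoroacetyl group) is the standard access to α′-diazo enones, which acid chlorides and diazomethane do not give cleanly because of pyrazoline formation.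

Step 10
Reactants: 13 cis-aryl diazoketone
Product: 16 3-[(1R)-1-(tert-butyldimethylsilyloxy)-4-methylpent-3-enyl]-5,8-bis(methoxymethoxy)naphthalen-1-ol, via aryl vinylketene 14 (not isolated), via ring-fusion dienone 15 (not isolated)
Conditions: hν (300 nm), degassed ClCH2CH2Cl, rt; then 80 °C
Reagents that add atoms: none
Why: Direct irradiation expels N2 from the diazoketone with 1,2-shift of the alkenyl carbon (C2 of the later quinone ring) from the carbonyl carbon to the diazo carbon (photochemical Wolff rearrangement), which makes the C2–C3 bond and turns the old carbonyl carbon into the ketene carbon C4 of 14. Ketene 14 is a hexatriene whose far double bond is the C4a=C8a bond of the dialkoxybenzene ring, so thermal disrotatory 6π electrocyclization at the free ortho carbon should make the C4–C4a bond and close the six-membered carbocycle (dienone 15), and a proton shift from the ring-fusion carbon to oxygen then gives naphthol 16. The closest known reaction type is the Wolff rearrangement–dienylketene electrocyclization benzannulation of unsaturated diazoketones, whose ring-closing stage is shared by the cyclobutenone and Dötz benzannulations. No stereocentre is set, because the sp3 ring-fusion carbon of 15 is lost on aromatization and the silyloxy-bearing (R) carbon is not involved. The step needs the aryl group cis to the ketene arm, which is fixed by the trans-hydrostannation of step 6 and kept through steps 8 and 9, and a single closure site, which is given because the other ortho carbon carries OMOM. It also needs migration to outrun carbene or ketene addition to the prenyl alkene, for which metal-free photolysis (concerted shift from the s-cis conformer) and the electron-rich arene terminus are relied on.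

Step 11
Reactants: 16 naphthol
Product: 17 2-[(1R)-1-(tert-butyldimethylsilyloxy)-4-methylpent-3-enyl]-5,8-bis(methoxymethoxy)naphthalene-1,4-dione
Conditions: (KSO3)2NO (2.5 equiv), KH2PO4 buffer, acetone/H2O, 0 °C to rt
Reagents that add atoms: potassium nitrosodisulfonate, [K+].[K+].[O]N(S(=O)(=O)[O-])S(=O)(=O)[O-]
Why: Teuber oxidation, in which the nitroxyl radical removes the phenolic hydrogen and a second equivalent couples at the free para carbon (C1), should give the 1,4-quinone after loss of imidodisulfonate.

Step 12
Reactants: 17 protected quinone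
Product: 18 (R)-shikonin, 5,8-dihydroxy-2-[(1R)-1-hydroxy-4-methylpent-3-enyl]naphthalene-1,4-dione
Conditions: HCl (3 M aq), MeOH/THF, rt
Reagents that add atoms: none
Why: Acid-catalysed acetal exchange should remove both aryl MOM groups (helped by the peri carbonyls) and solvolyse the silyl ether in the same flask, while the quinone-bound carbinol does not ionize and so keeps its (R) configuration.

Step 13
Reactants: 19 3-hydroxy-3-methylbutanoic acid; 10 acetyl chloride
Product: 20 3-acetoxy-3-methylbutanoic acid
Conditions: PhNMe2, CH2Cl2, 0 °C to rt; then H2O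
Reagents that add atoms: none
Why: O-Acetylation of the tertiary alcohol by acetyl chloride with a weak aniline base (the tert-butyl acetate protocol), any mixed anhydride at the carboxyl group being hydrolysed in the aqueous work-up.

Step 14
Reactants: 18 (R)-shikonin; 20 3-acetoxy-3-methylbutanoic acid
Product: 21 (1R)-1-(5,8-dihydroxy-1,4-dioxo-1,4-dihydronaphthalen-2-yl)-4-methylpent-3-enyl 3-acetoxy-3-methylbutanoate (target)
Conditions: DCC, DMAP (cat.), CH2Cl2, 0 °C to rt
Reagents that add atoms: none
Why: Steglich esterification should acylate only the side-chain alcohol, because both peri hydroxyls are locked in hydrogen bonds to the quinone carbonyls, and it retains configuration because the C–O bond at the stereocentre is not broken.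

**Compound list**

1 | 2,5-dihydroxybenzaldehyde | O=Cc1cc(O)ccc1O | starting material
2 | 2,5-bis(methoxymethoxy)benzaldehyde | O=Cc1cc(OCOC)ccc1OCOC | intermediate
3 | 2-ethynyl-1,4-bis(methoxymethoxy)benzene | C#Cc1cc(OCOC)ccc1OCOC | intermediate
4 | 4-methylpent-3-enoic acid | CC(C)=CCC(=O)O | starting material
5 | N-methoxy-N,4-dimethylpent-3-enamide | CC(C)=CCC(=O)N(C)OC | intermediate
6 | 1-[2,5-bis(methoxymethoxy)phenyl]-6-methylhept-5-en-1-yn-3-one | CC(C)=CCC(=O)C#Cc1cc(OCOC)ccc1OCOC | intermediate
7 | (3R)-1-[2,5-bis(methoxymethoxy)phenyl]-6-methylhept-5-en-1-yn-3-ol | O[C@H](CC=C(C)C)C#Cc1cc(OCOC)ccc1OCOC | intermediate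
8 | (1Z,3R)-1-[2,5-bis(methoxymethoxy)phenyl]-6-methyl-2-(tributylstannyl)hepta-1,5-dien-3-ol | COCOc1ccc(OCOC)c(/C=C(\[Sn](CCCC)(CCCC)CCCC)[C@H](O)CC=C(C)C)c1 | intermediate
9 | tert-butyldimethylsilyl ether of 8, (1Z,3R) | COCOc1ccc(OCOC)c(/C=C(\[Sn](CCCC)(CCCC)CCCC)[C@H](O[Si](C)(C)C(C)(C)C)CC=C(C)C)c1 | intermediate
10 | acetyl chloride | CC(=O)Cl | starting material
11 | (3Z)-4-[2,5-bis(methoxymethoxy)phenyl]-3-[(1R)-1-(tert-butyldimethylsilyloxy)-4-methylpent-3-enyl]but-3-en-2-one | COCOc1ccc(OCOC)c(/C=C(\C(C)=O)[C@H](O[Si](C)(C)C(C)(C)C)CC=C(C)C)c1 | intermediate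
12 | (5Z)-6-[2,5-bis(methoxymethoxy)phenyl]-5-[(1R)-1-(tert-butyldimethylsilyloxy)-4-methylpent-3-enyl]-1,1,1-trifluorohex-5-ene-2,4-dione (not isolated) | COCOc1ccc(OCOC)c(/C=C(\C(=O)CC(=O)C(F)(F)F)[C@H](O[Si](C)(C)C(C)(C)C)CC=C(C)C)c1 | intermediate
13 | (3Z)-4-[2,5-bis(methoxymethoxy)phenyl]-3-[(1R)-1-(tert-butyldimethylsilyloxy)-4-methylpent-3-enyl]-1-diazobut-3-en-2-one | COCOc1ccc(OCOC)c(/C=C(\C(=O)C=[N+]=[N-])[C@H](O[Si](C)(C)C(C)(C)C)CC=C(C)C)c1 | intermediate
14 | 4-[2,5-bis(methoxymethoxy)phenyl]-3-[(1R)-1-(tert-butyldimethylsilyloxy)-4-methylpent-3-enyl]buta-1,3-dien-1-one, aryl cis to the ketene arm (not isolated) | COCOc1ccc(OCOC)c(/C=C(\C=C=O)[C@H](O[Si](C)(C)C(C)(C)C)CC=C(C)C)c1 | intermediate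
15 | 3-[(1R)-1-(tert-butyldimethylsilyloxy)-4-methylpent-3-enyl]-5,8-bis(methoxymethoxy)-8aH-naphthalen-1-one, ring-fusion carbon unspecified (not isolated) | O=C1C=C([C@H](O[Si](C)(C)C(C)(C)C)CC=C(C)C)C=C2C(OCOC)=CC=C(OCOC)C12 | intermediate
16 | 3-[(1R)-1-(tert-butyldimethylsilyloxy)-4-methylpent-3-enyl]-5,8-bis(methoxymethoxy)naphthalen-1-ol | Oc1cc([C@H](O[Si](C)(C)C(C)(C)C)CC=C(C)C)cc2c(OCOC)ccc(OCOC)c12 | intermediate
17 | 2-[(1R)-1-(tert-butyldimethylsilyloxy)-4-methylpent-3-enyl]-5,8-bis(methoxymethoxy)naphthalene-1,4-dione | O=C1C=C([C@H](O[Si](C)(C)C(C)(C)C)CC=C(C)C)C(=O)c2c(OCOC)ccc(OCOC)c12 | intermediate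
18 | (R)-shikonin, 5,8-dihydroxy-2-[(1R)-1-hydroxy-4-methylpent-3-enyl]naphthalene-1,4-dione | O=C1C=C([C@H](O)CC=C(C)C)C(=O)c2c(O)ccc(O)c12 | intermediate
19 | 3-hydroxy-3-methylbutanoic acid | CC(C)(O)CC(=O)O | starting material
20 | 3-acetoxy-3-methylbutanoic acid | CC(=O)OC(C)(C)CC(=O)O | intermediate
21 | (1R)-1-(5,8-dihydroxy-1,4-dioxo-1,4-dihydronaphthalen-2-yl)-4-methylpent-3-enyl 3-acetoxy-3-methylbutanoate | CC(=O)OC(C)(C)CC(=O)O[C@H](CC=C(C)C)C1=CC(=O)c2c(O)ccc(O)c2C1=O | target

**Step count and risks**

Total: 14 steps. Longest linear sequence: 12 steps (steps 1, 2, 4 to 12 and 14, starting from 1).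

Most likely to fail, step 10. The carbene or the free ketene may be diverted by addition to the prenyl alkene (cyclopropanation, intramolecular [2+2]) or by ketene dimerization, and photoisomerization of the styrene-type alkene may take the aryl group out of reach before closure. The fallback avoids diazo and carbene chemistry; it sets out from 9 and comes back at 16. Iododestannylation of 9 (I2, CH2Cl2, 0 °C) would give the cis-aryl alkenyl iodide F1. Negishi coupling with the Reformatsky reagent BrZnCH2CO2Et (Pd2(dba)3, XPhos, THF, rt) would give the ethyl 4-aryl-but-3-enoate F2, and LiOH (THF/H2O) would give the butenoic acid F3. Stobbe-type cyclodehydration (NaOAc, Ac2O, 120 °C), an acylation of the free ortho carbon through the mixed anhydride, would give the naphthyl acetate F4, and K2CO3/MeOH would then give 16.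

Second, step 8. Tin-to-palladium transfer from the hindered, silyloxy-flanked stannane may be slow, so that protodestannylation or loss of alkene geometry takes over. The fallback sets out from 8 and comes back at 11, using the free hydroxyl to assist the metal transfer. Oxidative methoxycarbonylation of 8 (Pd(OAc)2, AsPh3, 1,4-benzoquinone, CO (1 atm), MeOH, rt) would give the cis-aryl hydroxy acrylate F5. TBSCl/imidazole would give the silyl ether F6, MeNHOMe·HCl/i-PrMgCl (THF, −20 °C) would give the Weinreb amide F7, and MeMgBr (THF, 0 °C) would give 11.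

Third, step 11. Radical coupling may occur at the less hindered ortho carbon instead of the para carbon that lies between the side chain and the peri OMOM group, or the dialkoxy ring may be over-oxidized. The fallback sets out from 16 and comes back at 18, using a two-electron ionic oxidation with capture by a small nucleophile. PhI(OAc)2 (2 equiv) in MeOH at 0 °C would give the para-quinone monoketal F8. The acid conditions of step 12 would then hydrolyse the ketal together with the MOM and silyl groups and give 18 directly.

**Further compounds**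

F1 | step 10 | (1Z)-alkenyl iodide from 9, aryl and iodine cis, (R) | COCOc1ccc(OCOC)c(/C=C(\I)[C@H](O[Si](C)(C)C(C)(C)C)CC=C(C)C)c1
F2 | step 10 | ethyl (3E)-4-[2,5-bis(methoxymethoxy)phenyl]-3-[(1R)-1-(tert-butyldimethylsilyloxy)-4-methylpent-3-enyl]but-3-enoate, aryl cis to the CH2CO2Et arm | COCOc1ccc(OCOC)c(/C=C(\CC(=O)OCC)[C@H](O[Si](C)(C)C(C)(C)C)CC=C(C)C)c1
F3 | step 10 | (3E)-4-[2,5-bis(methoxymethoxy)phenyl]-3-[(1R)-1-(tert-butyldimethylsilyloxy)-4-methylpent-3-enyl]but-3-enoic acid | COCOc1ccc(OCOC)c(/C=C(\CC(=O)O)[C@H](O[Si](C)(C)C(C)(C)C)CC=C(C)C)c1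
F4 | step 10 | 3-[(1R)-1-(tert-butyldimethylsilyloxy)-4-methylpent-3-enyl]-5,8-bis(methoxymethoxy)naphthalen-1-yl acetate | CC(=O)Oc1cc([C@H](O[Si](C)(C)C(C)(C)C)CC=C(C)C)cc2c(OCOC)ccc(OCOC)c12
F5 | step 8 | methyl (2Z)-3-[2,5-bis(methoxymethoxy)phenyl]-2-[(1R)-1-hydroxy-4-methylpent-3-enyl]prop-2-enoate | COCOc1ccc(OCOC)c(/C=C(\C(=O)OC)[C@H](O)CC=C(C)C)c1
F6 | step 8 | methyl (2Z)-3-[2,5-bis(methoxymethoxy)phenyl]-2-[(1R)-1-(tert-butyldimethylsilyloxy)-4-methylpent-3-enyl]prop-2-enoate | COCOc1ccc(OCOC)c(/C=C(\C(=O)OC)[C@H](O[Si](C)(C)C(C)(C)C)CC=C(C)C)c1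
F7 | step 8 | (2Z)-3-[2,5-bis(methoxymethoxy)phenyl]-2-[(1R)-1-(tert-butyldimethylsilyloxy)-4-methylpent-3-enyl]-N-methoxy-N-methylprop-2-enamide | COCOc1ccc(OCOC)c(/C=C(\C(=O)N(C)OC)[C@H](O[Si](C)(C)C(C)(C)C)CC=C(C)C)c1
F8 | step 11 | 3-[(1R)-1-(tert-butyldimethylsilyloxy)-4-methylpent-3-enyl]-4,4-dimethoxy-5,8-bis(methoxymethoxy)naphthalen-1(4H)-one | O=C1C=C([C@H](O[Si](C)(C)C(C)(C)C)CC=C(C)C)C(OC)(OC)c2c(OCOC)ccc(OCOC)c12
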